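**Plan**
- Numbering runs from C1 (lactone carbonyl) to C32 (OCH2). C6–C7, C14–C15 and C22–C23 of the saturated ring are first taken back to alkenes, and all three are then cut by retro-metathesis.
- The target is an unbranched 33-membered loop of one ester and 31 CH2 groups, so its 32 carbons split as 16 + 8 + 8. C1–C6 and C23–C32 with the ring oxygen are the 17-membered hexadecenolide 1 opened at its alkene. C7–C14 and C15–C22 are two eight-membered rings of cyclooctene 2.
- Forward, one ruthenium-catalysed ring-opening/cross/ring-closing metathesis merges 1 with two molecules of 2 into the 33-membered triene 4, passing through the one-insertion 25-membered ring 3. Hydrogenation then gives 5.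
- The molecule has a single ring, which arises in step 1. No open-chain compound is ever isolated.
- The target has no stereocentre, and the E/Z mixture of 4 disappears on saturation.

Key step: step 1

Assumption: the commercial lactone is taken as the 6-ene isomer drawn. A positional isomer of the alkene in the 17-membered ring would shift the alkene positions in 3 and 4 but would change neither the ring sizes nor 5.

**Step 1**
Reactants: 1 ω-6-hexadecenlactone (oxacycloheptadec-7-en-2-one, either alkene geometry); 2 cis-cyclooctene (2 equiv)
Product: 4 oxacyclotritriaconta-7,15,23-trien-2-one (E/Z mixture), via oxacyclopentacosa-7,15-dien-2-one 3 (not isolated)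
Conditions: second-generation Grubbs catalyst RuCl2(=CHPh)(PCy3)(H2IMes) (2 mol %), 1,4-benzoquinone (10 mol %), CH2Cl2 (0.03 M in 1), 40 °C, 2 added over 2 h, then 16 h; ethyl vinyl ether; SiO2, then C18 reversed-phase chromatography, off-size rings returned to the next run
Reagents that add atoms: none
Why: The ruthenium alkylidene opens strained 2 by [2+2] cycloaddition and cycloreversion through a metallacyclobutane, the new chain-end carbene exchanges with the C6=C7 alkene of 1 so that the one ester segment becomes flanked by C8 units, and the one-insertion ring 3 shed on the way is reopened by the same catalyst and takes up the second molecule of 2. The closest known reaction types are ring-expansion metathesis (ring opening, cross metathesis and ring closure in one pot) of cycloalkenes and the ruthenium-catalysed ring–chain equilibration of unsaturated macrolactones. The single new ring, the 33-membered one, closes in the ring-closing-metathesis mode when the chain-end carbene back-bites on a remote internal alkene of its own chain, so whichever of C6=C7, C14=C15 and C22=C23 is made last is the closing bond. No stereocentre is created, and the E/Z mixture at the three alkenes is irrelevant because step 2 saturates them. The selectivity needed is the number of C8 units per ester segment, which the substrates do not enforce: the 1:2 feed fixes the mean composition, ring strain keeps free 2 at a low level, and a moderate concentration below the ring–chain critical value keeps the material cyclic without pushing it back to the smallest strain-free rings as extreme dilution would, so only a statistical share of 4 can be expected per pass. What the structures do secure is that a ring with one ester segment and two C8 units has only one constitution and differs from its homologues by C8H14 and from ester-free and diester rings by polarity, so 4 can be cut out by chromatography and every off-size ring re-equilibrated in the next run, while 1,4-benzoquinone checks ruthenium-hydride alkene migration that would blur the eight-carbon spacing.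

**Step 2**
Reactants: 4 oxacyclotritriaconta-7,15,23-trien-2-one (E/Z mixture)
Product: 5 oxacyclotritriacontan-2-one (32-dotriacontanolide, the target)
Conditions: H2 (3 bar), 10% Pd/C, EtOAc/THF, 40 °C; hot filtration through Celite, recrystallisation from acetone
Reagents that add atoms: none
Why: Heterogeneous catalytic hydrogenation of unhindered 1,2-disubstituted alkenes over palladium is fast, leaves the lactone untouched and merges all alkene isomers of 4 into the one saturated ring 5, which has no stereocentre.

**Compound list**
1 | ω-6-hexadecenlactone (oxacycloheptadec-7-en-2-one, alkene geometry immaterial) | O=C1CCCCC=CCCCCCCCCCO1 | starting material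
2 | cis-cyclooctene | C1CCC/C=C\CC1 | starting material
3 | oxacyclopentacosa-7,15-dien-2-one (25-membered diene lactone, E/Z mixture, not isolated) | O=C1CCCCC=CCCCCCCC=CCCCCCCCCCO1 | intermediate
4 | oxacyclotritriaconta-7,15,23-trien-2-one (33-membered triene lactone, E/Z mixture) | O=C1CCCCC=CCCCCCCC=CCCCCCCC=CCCCCCCCCCO1 | intermediate
5 | oxacyclotritriacontan-2-one (32-dotriacontanolide) | O=C1CCCCCCCCCCCCCCCCCCCCCCCCCCCCCCCO1 | target

Total step count: 2. Longest linear sequence: 2 steps.

**Steps most likely to fail**
The route has only two steps. Step 1 is therefore entered twice, once for each of its two independent failure processes.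

1. **Step 1, selection of the ring size.**
   - Risk: the number of C8 units per ring is set only by statistics, so the share of the two-insertion ring may stay small even with recycling. Alkene migration may also shift ring sizes by single carbons until chromatography no longer resolves the series.
   - Fallback: no metathesis is used, and the chain length is fixed by a C16 + C16 coupling. It sets out from 1 and comes back at 5.
   - 1 is hydrogenated (H2, Pd/C) to hexadecanolide F1, which HBr in AcOH opens to 16-bromohexadecanoic acid F2.
   - Half of this acid is reduced with BH3·THF to 16-bromohexadecan-1-ol F3 and protected with dihydropyran and PPTS as 2-[(16-bromohexadecyl)oxy]oxane F4. Mg in THF then converts F4 into [16-(oxan-2-yloxy)hexadecyl]magnesium bromide F5.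
   - The other half of the bromo acid is deprotonated with MeMgCl and coupled with the Grignard reagent under Li2CuCl4 catalysis at −20 °C. This gives 32-(oxan-2-yloxy)dotriacontanoic acid F6.
   - Warm AcOH/THF/H2O frees 32-hydroxydotriacontanoic acid F7.
   - Yamaguchi macrolactonisation follows (2,4,6-trichlorobenzoyl chloride, Et3N, then slow addition to DMAP in hot toluene). It passes through 32-hydroxydotriacontanoic 2,4,6-trichlorobenzoic anhydride F8 and closes the C1–O bond to give 5.

2. **Step 1, engagement of the lactone alkene.**
   - Risk: homopolymerisation of 2 may run far ahead of exchange with the unstrained internal alkene of 1. Polymer may then separate, or the catalyst may decay, before the ester segment is spliced in.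
   - Fallback: an acyclic diene takes the place of the ring, with ethylene loss as driving force. It sets out from 1 and comes back at 4.
   - Ethenolysis of 1 (ethylene, 10 bar, first-generation Grubbs catalyst RuCl2(=CHPh)(PCy3)2, CH2Cl2) gives undec-10-en-1-yl hept-6-enoate F9. Its two terminal alkenes are fast chain-transfer sites.
   - This diene and two equivalents of 2 are then treated with RuCl2(=CHPh)(PCy3)(H2IMes) in CH2Cl2 at 40 °C under an argon sparge. Ring-opening cross metathesis and ring-closing metathesis, the established ring expansion of a cycloalkene by an α,ω-diene, give 4. It is isolated as in step 1.

3. **Step 2, completeness of saturation.**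
   - Risk: the waxy product may crystallise on the catalyst, or traces of ruthenium and quinone may poison the palladium surface. Reduction would then stop at partly saturated rings that co-crystallise with the product.
   - Fallback: a metal-free concerted hydrogen transfer. It sets out from 4 and comes back at 5.
   - 4 is heated with an excess of p-toluenesulfonyl hydrazide and NaOAc in refluxing THF/water. The diimide generated in the flask reduces the three unhindered alkenes in homogeneous solution and does not touch the ester.

**Further compounds**
F1 | step 1 | hexadecanolide (oxacycloheptadecan-2-one) | O=C1CCCCCCCCCCCCCCCO1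
F2 | step 1 | 16-bromohexadecanoic acid | OC(=O)CCCCCCCCCCCCCCCBr
F3 | step 1 | 16-bromohexadecan-1-ol | OCCCCCCCCCCCCCCCCBr
F4 | step 1 | 2-[(16-bromohexadecyl)oxy]oxane (racemic acetal) | BrCCCCCCCCCCCCCCCCOC1CCCCO1
F5 | step 1 | [16-(oxan-2-yloxy)hexadecyl]magnesium bromide | Br[Mg]CCCCCCCCCCCCCCCCOC1CCCCO1
F6 | step 1 | 32-(oxan-2-yloxy)dotriacontanoic acid | OC(=O)CCCCCCCCCCCCCCCCCCCCCCCCCCCCCCCOC1CCCCO1
F7 | step 1 | 32-hydroxydotriacontanoic acid | OC(=O)CCCCCCCCCCCCCCCCCCCCCCCCCCCCCCCO
F8 | step 1 | 32-hydroxydotriacontanoic 2,4,6-trichlorobenzoic anhydride | O=C(CCCCCCCCCCCCCCCCCCCCCCCCCCCCCCCO)OC(=O)c1c(Cl)cc(Cl)cc1Cl
F9 | step 1 | undec-10-en-1-yl hept-6-enoate | C=CCCCCC(=O)OCCCCCCCCCC=C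
F0 | step 2 | none | none
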